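**Assumption:** the target has no stereocentre (it is achiral), so no enantiocontrol is needed; the only stereochemical element on the way is the C=C geometry of the acrylic acids 12/13, which step 5 handles.

## Retrosynthetic overview

1. Target 15 ⇐ global O-deprotection (two MOM ethers, one acetate) of coumarin 14.
2. Key disconnection: lactone O1–C8a bond. 14 ⇐ 2,3-diarylacrylic acid 12, whose 2,6-dimethoxyaryl ring loses one of two equivalent OMe groups to the CO2H oxygen; the other OMe becomes 5-OMe.
3. 12 ⇐ Perkin condensation of arylacetic acid 9 with 4-hydroxy-2,6-dimethoxybenzaldehyde 10.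
4. 9 ⇐ aryl bromide 5 + zinc ester enolate; 5 ⇐ 4-bromoresorcinol 1 by MOM protection and lithiation/prenylation between the two OMOM groups.
5. Ring order: both benzene rings are bought; the pyran-2-one ring is the only ring formed, last, by the C–O closure.

## Route

**Step 1**
Reactants: 1 4-bromobenzene-1,3-diol (4-bromoresorcinol)
Product: 2 1-bromo-2,4-bis(methoxymethoxy)benzene
Conditions: NaH, MOMCl, DMF, 0 °C → rt
Reagents that add atoms: chloromethyl methyl ether (MOMCl), COCCl
Why: Williamson-type O-alkylation of both sodium phenoxides with MOMCl is a standard MOM protection, and the OMOM groups later direct the metalation.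

**Step 2**
Reactants: 2 1-bromo-2,4-bis(methoxymethoxy)benzene; 3 1-bromo-3-methylbut-2-ene (prenyl bromide)
Product: 5 1-bromo-2,4-bis(methoxymethoxy)-3-(3-methylbut-2-en-1-yl)benzene, via aryllithium 4 (not isolated)
Conditions: LDA, THF, −78 °C; then 3, −78 °C → rt
Reagents that add atoms: none
Why: Directed ortho-metalation: the C–H flanked by two OMOM groups is the most acidic and doubly chelated site, the amide base does not undergo Br/Li exchange, and the aryllithium alkylates the primary allylic bromide at its α-carbon (SN2).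

**Step 3**
Reactants: 5 1-bromo-2,4-bis(methoxymethoxy)-3-(3-methylbut-2-en-1-yl)benzene; 6 ethyl bromoacetate
Product: 9 2-[2,4-bis(methoxymethoxy)-3-(3-methylbut-2-en-1-yl)phenyl]acetic acid, via Reformatsky reagent 7 (not isolated), via ethyl arylacetate 8 (not isolated)
Conditions: Zn dust (TMSCl-activated), 6, THF, 40 °C; then 5, Pd(dba)2 (2 mol%), Q-Phos (2 mol%), THF, rt → 50 °C; then LiOH·H2O, MeOH/H2O, 40 °C; cold dilute HCl to pH 4
Reagents that add atoms: lithium hydroxide, [Li+].[OH-]
Why: Pd-catalysed Negishi-type coupling of an aryl bromide with a zinc ester enolate (Reformatsky reagent) runs under near-neutral conditions that spare MOM and prenyl, and saponification in the same pot gives the acid.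

**Step 4**
Reactants: 9 2-[2,4-bis(methoxymethoxy)-3-(3-methylbut-2-en-1-yl)phenyl]acetic acid; 10 4-hydroxy-2,6-dimethoxybenzaldehyde
Product: 12 (E)-3-[4-(acetyloxy)-2,6-dimethoxyphenyl]-2-[2,4-bis(methoxymethoxy)-3-(3-methylbut-2-en-1-yl)phenyl]prop-2-enoic acid, via O-acetyl aldehyde 11 (not isolated)
Conditions: Ac2O, Et3N, 110 °C; then H2O, 60 °C; aq. citric acid
Reagents that add atoms: acetic anhydride, CC(=O)OC(C)=O
Why: Perkin (Oglialoro) condensation: Ac2O first acetylates the para-OH, which removes the deactivating phenoxide, then the activated arylacetate condenses with the aldehyde and eliminates to the usual E acid (aryl groups cis); the geometry is not critical because step 5 equilibrates it.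

**Step 5**
Reactants: 12 (E)-3-[4-(acetyloxy)-2,6-dimethoxyphenyl]-2-[2,4-bis(methoxymethoxy)-3-(3-methylbut-2-en-1-yl)phenyl]prop-2-enoic acid
Product: 14 3-[2,4-bis(methoxymethoxy)-3-(3-methylbut-2-en-1-yl)phenyl]-5-methoxy-2-oxo-2H-chromen-7-yl acetate, via (Z)-acrylic acid 13 (not isolated)
Conditions: 3,6-di-tert-butyl-9-mesityl-10-phenylacridinium tetrafluoroborate (5 mol%), 2,6-lutidine (20 mol%), DCE/HFIP 4:1, 456 nm LEDs, N2, 30 °C
Reagents that add atoms: none
Why: Proposed new method: a redox-neutral photocatalytic ipso-SNAr lactonisation in which the excited acridinium (E* about +2.0 V vs SCE) oxidises the electron-rich diarylacrylic acid to its radical cation, whose weakened C=C bond lets E and Z interconvert (back electron transfer returns both neutral isomers, 13 included), and only in the Z form can the CO2H add to one of the two equivalent, positively charged MeO-bearing ipso carbons (six-membered closure), after which HFIP-assisted loss of MeOH rearomatises to the coumarin radical cation that is reduced by the acridine radical, so no oxidant is needed and the prenyl, MOM and acetate groups are spared; the closest known reaction types are cation-radical-accelerated SNAr of methoxyarenes with N-nucleophiles under acridinium photocatalysis and the photocatalytic E→Z isomerisation/oxidative C–H lactonisation of cinnamic acids to coumarins.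

**Step 6**
Reactants: 14 3-[2,4-bis(methoxymethoxy)-3-(3-methylbut-2-en-1-yl)phenyl]-5-methoxy-2-oxo-2H-chromen-7-yl acetate
Product: 15 3-[2,4-dihydroxy-3-(3-methylbut-2-en-1-yl)phenyl]-7-hydroxy-5-methoxy-2H-chromen-2-one
Conditions: 1 M HCl in MeOH, 25–35 °C
Reagents that add atoms: none
Why: Acid-catalysed transacetalisation removes both MOM ethers and methanolysis removes the aryl acetate in one operation, and dilute acid at or below 35 °C leaves the prenyl group (no chroman closure onto the neighbouring phenols), the 5-OMe and the lactone intact.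

## Compound list

1 | 4-bromobenzene-1,3-diol | Oc1ccc(Br)c(O)c1 | starting material
2 | 1-bromo-2,4-bis(methoxymethoxy)benzene | COCOc1ccc(Br)c(OCOC)c1 | intermediate
3 | 1-bromo-3-methylbut-2-ene | CC(C)=CCBr | starting material
4 | [3-bromo-2,6-bis(methoxymethoxy)phenyl]lithium | [Li]c1c(OCOC)ccc(Br)c1OCOC | intermediate
5 | 1-bromo-2,4-bis(methoxymethoxy)-3-(3-methylbut-2-en-1-yl)benzene | COCOc1ccc(Br)c(OCOC)c1CC=C(C)C | intermediate
6 | ethyl bromoacetate | CCOC(=O)CBr | starting material
7 | bromo(2-ethoxy-2-oxoethyl)zinc | CCOC(=O)C[Zn]Br | intermediate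
8 | ethyl 2-[2,4-bis(methoxymethoxy)-3-(3-methylbut-2-en-1-yl)phenyl]acetate | CCOC(=O)Cc1ccc(OCOC)c(CC=C(C)C)c1OCOC | intermediate
9 | 2-[2,4-bis(methoxymethoxy)-3-(3-methylbut-2-en-1-yl)phenyl]acetic acid | OC(=O)Cc1ccc(OCOC)c(CC=C(C)C)c1OCOC | intermediate
10 | 4-hydroxy-2,6-dimethoxybenzaldehyde | COc1cc(O)cc(OC)c1C=O | starting material
11 | 4-formyl-3,5-dimethoxyphenyl acetate | COc1cc(OC(C)=O)cc(OC)c1C=O | intermediate
12 | (E)-3-[4-(acetyloxy)-2,6-dimethoxyphenyl]-2-[2,4-bis(methoxymethoxy)-3-(3-methylbut-2-en-1-yl)phenyl]prop-2-enoic acid | OC(=O)/C(c1ccc(OCOC)c(CC=C(C)C)c1OCOC)=C/c1c(OC)cc(OC(C)=O)cc1OC | intermediate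
13 | (Z)-3-[4-(acetyloxy)-2,6-dimethoxyphenyl]-2-[2,4-bis(methoxymethoxy)-3-(3-methylbut-2-en-1-yl)phenyl]prop-2-enoic acid | OC(=O)/C(c1ccc(OCOC)c(CC=C(C)C)c1OCOC)=C\c1c(OC)cc(OC(C)=O)cc1OC | intermediate
14 | 3-[2,4-bis(methoxymethoxy)-3-(3-methylbut-2-en-1-yl)phenyl]-5-methoxy-2-oxo-2H-chromen-7-yl acetate | COc1cc(OC(C)=O)cc2oc(=O)c(-c3ccc(OCOC)c(CC=C(C)C)c3OCOC)cc12 | intermediate
15 | 3-[2,4-dihydroxy-3-(3-methylbut-2-en-1-yl)phenyl]-7-hydroxy-5-methoxy-2H-chromen-2-one | COc1cc(O)cc2oc(=O)c(-c3ccc(O)c(CC=C(C)C)c3O)cc12 | target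

## Step count and risk

Total step count: 6. Longest linear sequence: 6 steps (1 → 2 → 5 → 9 → 12 → 14 → 15).

**Step 5 (the proposed new photochemical lactonisation).** It may fail through oxidation of the prenyl alkene, unproductive E/Z cycling, or decarboxylation. The fallback uses only known chemistry, sets out from aldehyde 10 (together with acid 9) and comes back to the route at 14, bypassing 12. BCl3 in CH2Cl2 (−78 → 0 °C) cleaves one of the two equivalent methyl ethers ortho to the formyl group by chelation and gives 2,4-dihydroxy-6-methoxybenzaldehyde F1. Heating F1 with acid 9 in Ac2O/Et3N at 110 °C is the classical Perkin–Oglialoro coumarin synthesis: the salicyl OH closes the lactone, the 7-OH is acetylated, and 14 is obtained directly.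

**Step 4 (Perkin condensation on a 2,6-disubstituted, electron-rich aldehyde).** The thermal condensation may stall. The fallback sets out from acid 9 and O-acetyl aldehyde 11 (made separately from 10 with Ac2O/pyridine and isolated) and comes back at 12. Acid 9 is deprotonated twice with LDA (THF, −78 °C) and the enediolate is added to 11 at −78 °C (Ivanov-type aldol under kinetic control). This gives 3-[4-(acetyloxy)-2,6-dimethoxyphenyl]-2-[2,4-bis(methoxymethoxy)-3-(3-methylbut-2-en-1-yl)phenyl]-3-hydroxypropanoic acid F2 as a mixture of racemic diastereomers. F2 is dehydrated with Ac2O/Et3N/DMAP at 50 °C to 12; an E/Z mixture is acceptable because step 5 equilibrates the geometry.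

**Step 2 (amide-base lithiation of a bromoarene and prenylation).** Incomplete metalation or metalation next to bromine would cost the route. The fallback sets out from prenyl bromide 3 (with resorcinol as an extra purchased material) and comes back at 5, adding one step. Resorcinol is protected with NaH/MOMCl to 1,3-bis(methoxymethoxy)benzene F3. n-BuLi (THF, 0 °C) lithiates C2 and 3 alkylates it to 1,3-bis(methoxymethoxy)-2-(3-methylbut-2-en-1-yl)benzene F4. NBS in MeCN at −20 °C then brominates the activated ring para to an OMOM group to give 5.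

## Further compounds

F1 | step 5 | 2,4-dihydroxy-6-methoxybenzaldehyde | COc1cc(O)cc(O)c1C=O
F2 | step 4 | 3-[4-(acetyloxy)-2,6-dimethoxyphenyl]-2-[2,4-bis(methoxymethoxy)-3-(3-methylbut-2-en-1-yl)phenyl]-3-hydroxypropanoic acid (mixture of racemic diastereomers) | OC(=O)C(c1ccc(OCOC)c(CC=C(C)C)c1OCOC)C(O)c1c(OC)cc(OC(C)=O)cc1OC
F3 | step 2 | 1,3-bis(methoxymethoxy)benzene | COCOc1cccc(OCOC)c1
F4 | step 2 | 1,3-bis(methoxymethoxy)-2-(3-methylbut-2-en-1-yl)benzene | COCOc1cccc(OCOC)c1CC=C(C)C
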